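In a one-step world, starting material and coupling partner have a single way to go, and there is no share between two products to move. Here there are two reversible ways, to target and to isomer of the product, so I asked how much the vessel could move the share of target between them.

| flask | starting material | coupling partner | protic impurity | remark | time |
|---|---|---|---|---|---|
| dusk | 0.19 M | 1.5 equiv | 0.19 M | run made earlier |  |
| dawn | 0.19 M | 1.5 equiv | 0.095 M | run made earlier |  |
| noon | 0.19 M | 1.5 equiv | 0.14 M | run made earlier |  |
| autumn | 0.19 M | 0.75 equiv | 0.19 M | run made earlier |  |
| east | 0.19 M | 1.50 equiv | 0.190 M | everything together in a closed stirred flask, run for 80 min | 80 min |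
| north-west | 0.19 M | 1.50 equiv | 0.190 M | one stirred flow tank at steady state, fed with the mixture as stated, mean residence time 800 min |  |
| south-west | 0.19 M (fed, over 80.0 min) | 1.50 equiv | 0.190 M | all but starting material at the start; starting material goes in evenly over 80.0 min, the run ends at 80 min | 80 min |
| north | 0.19 M | 1.50 equiv | 0.190 M | one stirred flow tank at steady state, fed with the mixture as stated, mean residence time 80 min |  |

| run | time / min | target / % | isomer of the product / % | starting material / % |
|---|---|---|---|---|
| dusk | 15.0 | 20.8 | 43.1 | 34.9 |
| dusk | 30.0 | 18.9 | 40.8 | 33.1 |
| dusk | 50.0 | 18.7 | 40.5 | 29.5 |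
| dusk | 60.0 | 16.3 | 40.2 | 28.9 |
| dusk | 80.0 | 17.7 | 41.2 | 29.5 |
| dawn | 6.00 | 24.8 | 33.9 | 39.3 |
| dawn | 12.0 | 21.3 | 42.0 | 34.9 |
| dawn | 25.0 | 20.4 | 45.5 | 36.3 |
| dawn | 40.0 | 18.9 | 43.5 | 31.7 |
| dawn | 80.0 | 18.8 | 42.1 | 32.6 |
| noon | 15.0 | 19.9 | 42.1 | 34.8 |
| noon | 30.0 | 20.0 | 42.8 | 35.5 |
| noon | 50.0 | 19.2 | 41.0 | 31.6 |
| noon | 60.0 | 17.7 | 41.5 | 32.3 |
| noon | 80.0 | 19.8 | 42.3 | 29.9 |
| autumn | 15.0 | 14.2 | 26.3 | 52.1 |
| autumn | 30.0 | 12.5 | 24.8 | 50.9 |
| autumn | 50.0 | 12.1 | 24.9 | 46.7 |
| autumn | 60.0 | 11.5 | 26.3 | 46.8 |
| autumn | 80.0 | 11.1 | 23.9 | 43.5 |

(readings scatter by 1 percentage point)

- the stated concentrations are those of everything mixed, before any reaction; amounts are the same in each set-up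
- steps under discussion: starting material + coupling partner <-> target; starting material + coupling partner <-> isomer of the product; starting material -> decomposition product; starting material + protic impurity -> quenched substrate
- the feed brings no volume worth counting
- the earlier runs were made in a closed, stirred flask

1. the set-up with the highest share of target in all that became target or isomer of the product, at the outlet or at the end ("none" if the first two lie within 2 percentage points) (east / north-west / south-west / north / none)
2. share of target in all that became target or isomer of the product, at the outlet or at the end, east
3. share of target in all that became target or isomer of the product, at the outlet or at the end, north-west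
4. share of target in all that became target or isomer of the product, at the outlet or at the end, south-west
5. share of target in all that became target or isomer of the product, at the outlet or at the end, north

I began with two extreme flasks that can be solved in the head. Under kinetic control what forms stays as it formed, and the share is that of the fresh mixture. Under thermodynamic control the mixture has come to rest, and the last readings of the earlier runs put that resting share at 31.1%.

The real flask lies between them, and I placed it by how long it has had to forget. The dawn run read a share of target of 42.2% at 6.00 min and 33.6% at 12.0 min. From the fall of the excess over the resting share I read, roughly, with readings that scatter by 1 percentage point, 4.04 min, the time for that excess to fall by a factor e, which I called the memory time. Carried back to the start, the same fall gave a rough fresh excess of 49 points.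

In powers of ten, at that memory time a closed flask forgets one power every 9.30 min, so I reckoned east to have lost 8.61 powers at its end. A tank keeps receiving fresh feed, and I took its excess to be the fresh excess times the memory time over the memory time plus the residence time. That made 2.30 powers for north-west and 1.32 for north. I therefore reckoned 31.4% for north-west and 33.5% for north. I set south-west, with its fresh last feed, near north, and so answered none.

The forecast gave 31% for east, 31.2% for north-west, 33% for south-west and 32.5% for north, so none, holding, with a relaxation of about 4 min, that "Every set-up therefore lies far beyond that timescale." Its north stood below mine.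

The flask gave 31.3% for east, 31.7% for north-west, 33.0% for south-west and 33.3% for north, so none. To overturn that, north would have had to lead south-west by 2 points, and it led by 0.30 points. The outlet of north held 18.8% of the charge as target and 37.8% as isomer of the product. The memory time put north above north-west by 2.1 points, against 1.6 points found. East, reckoned 8.61 powers down at its end, stood at 31.4% after 800 min.

    starting material + coupling partner ⇌ target (K = 3.50 M⁻¹, k = 0.0350 M⁻¹ s⁻¹)
    starting material + coupling partner ⇌ isomer of the product (K = 7.60 M⁻¹, k = 0.0150 M⁻¹ s⁻¹)
    starting material → decomposition product (k = 1.00 × 10⁻⁷ s⁻¹)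
    starting material + protic impurity → quenched substrate (k = 5.00 × 10⁻⁴ M⁻¹ s⁻¹)

The numbers in the tables are calculated for substances that don't exist, noise included.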